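**Retrosynthetic overview**
1. Target 13 ⇒ aryl bromide 11 + (E)-propenyl boronate 12 (Suzuki–Miyaura; the propenyl group goes on last).
2. 11 ⇒ ortho-quinone methide 9 + chiral benzylidene sulfonium ylide 8: asymmetric [4+1] annulation that forms C3–C2, C2–O and both stereocentres (the new step).
3. 9 ⇐ base-labile sulfone 4 ⇐ paeonol 1 (bromination, reduction, sulfinate substitution); 8 ⇐ sulfonium salt 7 ⇐ 3,4,5-trimethoxybenzyl bromide 5 + (−)-isothiocineole 6.
4. Ring order: both benzene rings are bought; the dihydrofuran ring is the only ring made (step 5).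

Assumption: (−)-isothiocineole 6 is bought (it is also made in one step from (S)-limonene), and its sense of induction in step 5 is taken from its epoxidation behaviour as recalled and modelled, not verified; if the sense proved opposite, the (1R,4R,5R) sulfide would be used with nothing else changed.

The target is (2R,3R), 2,3-trans, with an (E)-propenyl group at C5 and OMe at C6.

**Step 1**
Reactants: 1 paeonol (1-(2-hydroxy-4-methoxyphenyl)ethan-1-one)
Product: 2 1-(5-bromo-2-hydroxy-4-methoxyphenyl)ethan-1-one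
Conditions: NBS (1.05 equiv), MeCN, 0 °C → rt
Reagents that add atoms: N-bromosuccinimide, O=C1CCC(=O)N1Br
Why: Electrophilic aromatic bromination (SEAr) goes to C5, which is para to the hydroxyl and ortho to the methoxy group, whereas C3 is flanked by two oxygens.

**Step 2**
Reactants: 2 1-(5-bromo-2-hydroxy-4-methoxyphenyl)ethan-1-one
Product: 3 rac-4-bromo-2-(1-hydroxyethyl)-5-methoxyphenol
Conditions: NaBH4 (1.5 equiv), MeOH–THF, 0 °C; sat. NH4Cl work-up, used crude
Reagents that add atoms: none
Why: Borohydride 1,2-reduction of the aryl ketone; the new carbinol centre is racemic and is erased when the quinone methide forms.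

**Step 3**
Reactants: 3 rac-4-bromo-2-(1-hydroxyethyl)-5-methoxyphenol
Product: 4 rac-4-bromo-5-methoxy-2-[1-(4-methylbenzenesulfonyl)ethyl]phenol
Conditions: TolSO2Na (2 equiv), HCO2H–H2O (1:1), rt; product filtered
Reagents that add atoms: sodium 4-methylbenzenesulfinate, [Na+].[O-]S(=O)c1ccc(C)cc1
Why: Acid-promoted SN1 substitution in which the ortho-hydroxy/para-methoxy-stabilised benzylic cation is captured at sulfur by the sulfinate, giving a crystalline, base-labile sulfone whose stereocentre is erased later.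

**Step 4**
Reactants: 5 3,4,5-trimethoxybenzyl bromide (5-(bromomethyl)-1,2,3-trimethoxybenzene); 6 (−)-isothiocineole ((1S,4S,5S)-4,7,7-trimethyl-6-thiabicyclo[3.2.1]octane)
Product: 7 (1S,4S,5S,6S)-4,7,7-trimethyl-6-[(3,4,5-trimethoxyphenyl)methyl]-6-thiabicyclo[3.2.1]octan-6-ium trifluoromethanesulfonate
Conditions: LiOTf (3 equiv), CH2Cl2–H2O (1:1), rt, 48 h; crystallised
Reagents that add atoms: lithium trifluoromethanesulfonate, [Li+].[O-]S(=O)(=O)C(F)(F)F
Why: SN2 S-alkylation of the sulfide on its exo lone pair gives a single sulfonium diastereomer, and exchange of bromide for non-nucleophilic triflate prevents dealkylation.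

**Step 5**
Reactants: 4 rac-4-bromo-5-methoxy-2-[1-(4-methylbenzenesulfonyl)ethyl]phenol; 7 the sulfonium triflate
Product: 11 (2R,3R)-5-bromo-6-methoxy-3-methyl-2-(3,4,5-trimethoxyphenyl)-2,3-dihydro-1-benzofuran, via sulfonium ylide 8 (not isolated), via ortho-quinone methide 9 (not isolated), via betaine 10 (not isolated)
Conditions: 7 (1.2 equiv), Cs2CO3 (3 equiv), CH2Cl2, −20 °C → rt, slow addition of 4; cis isomer removed and sulfide 6 recovered on chromatography; recrystallise to upgrade ee
Reagents that add atoms: none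
Why: Proposed new method: asymmetric [4+1] annulation of an alkyl-substituted ortho-quinone methide with a chiral benzylidene sulfonium ylide — Cs2CO3 deprotonates phenol 4 (sulfinate loss gives the (E)-quinone methide 9) and salt 7 (ylide 8); aromatisation-driven, irreversible 1,4-addition of the ylide carbon to the methide carbon gives betaine 10, whose phenoxide displaces the sulfide by 5-exo-tet SN2 with inversion; the ylide reacts through the conformer with aryl syn to the sulfur lone pair and on the face remote from the CMe2 group (the face selection expected to give (S,S)-epoxides from aldehydes with this sulfide enantiomer), which fixes C2 as R after inversion, and the approach that keeps aryl anti to the methide methyl gives the 2,3-trans (3R) isomer as in reported ylide/quinone methide annulations; the closest known reactions are racemic sulfur-ylide/ortho-quinone methide [4+1] annulations with carbonyl-stabilised ylides and asymmetric benzylidene transfer from isothiocineole sulfonium salts to aldehydes, imines and Michael acceptors.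

**Step 6**
Reactants: 11 (2R,3R)-5-bromo-6-methoxy-3-methyl-2-(3,4,5-trimethoxyphenyl)-2,3-dihydro-1-benzofuran; 12 (E)-prop-1-enylboronic acid pinacol ester
Product: 13 (2R,3R)-6-methoxy-3-methyl-5-[(E)-prop-1-en-1-yl]-2-(3,4,5-trimethoxyphenyl)-2,3-dihydro-1-benzofuran
Conditions: 12 (1.5 equiv), Pd(dppf)Cl2 (5 mol %), K2CO3 (3 equiv), 1,4-dioxane–H2O (5:1), 85 °C
Reagents that add atoms: none
Why: Suzuki–Miyaura cross-coupling proceeds with retention of alkene geometry, and the mildly basic conditions do not touch the C2/C3 stereocentres.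

**Compound list**
1 | paeonol, 1-(2-hydroxy-4-methoxyphenyl)ethan-1-one | CC(=O)c1ccc(OC)cc1O | starting material
2 | 1-(5-bromo-2-hydroxy-4-methoxyphenyl)ethan-1-one | CC(=O)c1cc(Br)c(OC)cc1O | intermediate
3 | rac-4-bromo-2-(1-hydroxyethyl)-5-methoxyphenol | CC(O)c1cc(Br)c(OC)cc1O | intermediate
4 | rac-4-bromo-5-methoxy-2-[1-(4-methylbenzenesulfonyl)ethyl]phenol | CC(c1cc(Br)c(OC)cc1O)S(=O)(=O)c1ccc(C)cc1 | intermediate
5 | 3,4,5-trimethoxybenzyl bromide, 5-(bromomethyl)-1,2,3-trimethoxybenzene | COc1cc(CBr)cc(OC)c1OC | starting material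
6 | (−)-isothiocineole, (1S,4S,5S)-4,7,7-trimethyl-6-thiabicyclo[3.2.1]octane | C[C@H]1CC[C@H]2C[C@@H]1SC2(C)C | starting material
7 | (1S,4S,5S,6S)-4,7,7-trimethyl-6-[(3,4,5-trimethoxyphenyl)methyl]-6-thiabicyclo[3.2.1]octan-6-ium trifluoromethanesulfonate (benzyl on the exo face of sulfur) | C[C@H]1CC[C@H]2C[C@@H]1[S@+](Cc1cc(OC)c(OC)c(OC)c1)C2(C)C.[O-]S(=O)(=O)C(F)(F)F | intermediate
8 | sulfonium ylide, (1S,4S,5S,6S)-4,7,7-trimethyl-6-thiabicyclo[3.2.1]octan-6-ium-6-yl (3,4,5-trimethoxyphenyl)methanide | C[C@H]1CC[C@H]2C[C@@H]1[S@+]([CH-]c1cc(OC)c(OC)c(OC)c1)C2(C)C | intermediate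
9 | ortho-quinone methide, (6E)-4-bromo-6-ethylidene-3-methoxycyclohexa-2,4-dien-1-one | C/C=C1\C=C(Br)C(OC)=CC1=O | intermediate
10 | betaine, 4-bromo-5-methoxy-2-{(1S,2R)-1-[(1S,4S,5S)-4,7,7-trimethyl-6-thiabicyclo[3.2.1]octan-6-ium-6-yl]-1-(3,4,5-trimethoxyphenyl)propan-2-yl}phenolate | C[C@H]1CC[C@H]2C[C@@H]1[S@+]([C@H](c1cc(OC)c(OC)c(OC)c1)[C@H](C)c1cc(Br)c(OC)cc1[O-])C2(C)C | intermediate
11 | (2R,3R)-5-bromo-6-methoxy-3-methyl-2-(3,4,5-trimethoxyphenyl)-2,3-dihydro-1-benzofuran | Brc1cc2c(cc1OC)O[C@@H](c1cc(OC)c(OC)c(OC)c1)[C@@H]2C | intermediate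
12 | (E)-prop-1-enylboronic acid pinacol ester, 4,4,5,5-tetramethyl-2-[(E)-prop-1-en-1-yl]-1,3,2-dioxaborolane | C/C=C/B1OC(C)(C)C(C)(C)O1 | starting material
13 | (2R,3R)-6-methoxy-3-methyl-5-[(E)-prop-1-en-1-yl]-2-(3,4,5-trimethoxyphenyl)-2,3-dihydro-1-benzofuran | C/C=C/c1cc2c(cc1OC)O[C@@H](c1cc(OC)c(OC)c(OC)c1)[C@@H]2C | target

**Step count**
Total steps: 6. Longest linear sequence: 5 (steps 1, 2, 3, 5, 6).

**Three steps most likely to fail**

Step 5 (the proposed new step). Risks: the methyl-substituted quinone methide 9 may tautomerise to the 2-vinylphenol, the trans/cis ratio is set kinetically, and the enantioselectivity on this acceptor class is untested. The fallback uses known chemistry, sets out from 12 and comes back to the route at 13. Suzuki–Miyaura coupling of 12 with commercial 5-bromo-1,2,3-trimethoxybenzene gives (E)-isoelemicin F1. The documented Ti(IV)–TADDOLate-promoted formal [3+2] cycloaddition of 2-methoxy-1,4-benzoquinone with (E)-propenylarenes (CH2Cl2, −78 °C, any cyclobutane adduct rearranged with acid) then gives the trans phenol (2R,3R)-6-methoxy-3-methyl-2-(3,4,5-trimethoxyphenyl)-2,3-dihydro-1-benzofuran-5-ol F2, using the TADDOL enantiomer that delivers the (2R,3R) series. Tf2O/pyridine gives the aryl triflate F3, which is coupled with 12 under the step 6 conditions to give 13.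

Step 3. Risks: the electron-rich diol 3 may oligomerise in acid, or sulfone 4 may lose sulfinate on handling. The fallback changes the quinone methide precursor, sets out from 3 and comes back at 9. Ac2O/pyridine/DMAP gives the diacetate 4-bromo-2-(1-acetoxyethyl)-5-methoxyphenyl acetate F4. In the step 5 flask (7, Cs2CO3, CH2Cl2, 2 equiv MeOH) methanolysis of the aryl acetate frees the phenoxide, which expels the benzylic acetate to give 9, and 9 goes on to 11.

Step 6. Risks: slow oxidative addition into the electron-rich ortho-methoxy bromide, protodeboronation of 12, or E/Z erosion. The fallback avoids palladium, sets out from 11 and comes back at 13. Br/Li exchange (n-BuLi, THF, −78 °C) and a DMF quench give the aldehyde (2R,3R)-6-methoxy-3-methyl-2-(3,4,5-trimethoxyphenyl)-2,3-dihydro-1-benzofuran-5-carbaldehyde F5. Julia–Kocienski olefination with 5-(ethanesulfonyl)-1-phenyl-1H-tetrazole and KHMDS (DME, −60 °C → rt) gives the (E)-propenyl compound 13.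

**Further compounds**
F1 | step 5 | (E)-isoelemicin, 1,2,3-trimethoxy-5-[(E)-prop-1-en-1-yl]benzene | C/C=C/c1cc(OC)c(OC)c(OC)c1
F2 | step 5 | (2R,3R)-6-methoxy-3-methyl-2-(3,4,5-trimethoxyphenyl)-2,3-dihydro-1-benzofuran-5-ol | Oc1cc2c(cc1OC)O[C@@H](c1cc(OC)c(OC)c(OC)c1)[C@@H]2C
F3 | step 5 | (2R,3R)-6-methoxy-3-methyl-2-(3,4,5-trimethoxyphenyl)-2,3-dihydro-1-benzofuran-5-yl trifluoromethanesulfonate | O=S(=O)(Oc1cc2c(cc1OC)O[C@@H](c1cc(OC)c(OC)c(OC)c1)[C@@H]2C)C(F)(F)F
F4 | step 3 | rac-4-bromo-2-(1-acetoxyethyl)-5-methoxyphenyl acetate | CC(OC(C)=O)c1cc(Br)c(OC)cc1OC(C)=O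
F5 | step 6 | (2R,3R)-6-methoxy-3-methyl-2-(3,4,5-trimethoxyphenyl)-2,3-dihydro-1-benzofuran-5-carbaldehyde | O=Cc1cc2c(cc1OC)O[C@@H](c1cc(OC)c(OC)c(OC)c1)[C@@H]2C
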